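## Retrosynthetic overview

1. The methyl ester comes from one-step oxidation of a 2-(1,2-dioxolan-3-yl)ethanol.
2. The 1,2-dioxolane closes by 5-exo attack of a tertiary hydroperoxide on a chiral 2,2-disubstituted oxetane; inversion there fixes C3. The hydroperoxide comes from cobalt-catalysed silylperoxidation of a 1,1-disubstituted alkene. C5 is formed without control and the two ring diastereomers are separated.
3. The alkene is cut at C5–C6 by a late Negishi coupling of fragment A (C1–C5 oxetanyl enol triflate) with fragment B (C6–C13 phenylalkylzinc); 12 and 15 of the 27 non-hydrogen atoms of the target lie on either side of this bond.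
4. Fragment A comes from (R)-2-methylglycidol and isopropenyl Grignard. Fragment B comes from (S)-3-bromo-2-methylpropan-1-ol, PhMgBr and 1,5-dibromopentane, so C7 is from the chiral pool.
5. Ring order: oxirane (bought), then oxetane (step 3), then 1,2-dioxolane (step 13); the benzene ring is bought.

Assumption: positions are numbered as in the parent acid (C1 ester carbon, C3 and C5 the two ring carbons, C7 the side-chain stereocentre), and the two Grignard solutions and both four-carbon chiral building blocks are bought.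

## Route

**Step 1**
Reactants: 1 [(2R)-2-methyloxiran-2-yl]methanol; 2 prop-1-en-2-ylmagnesium bromide
Product: 3 (2S)-2,4-dimethylpent-4-ene-1,2-diol
Conditions: 2 (2.5 equiv), CuI (10 mol %), THF, −30 → 0 °C
Reagents that add atoms: none
Why: Copper-catalysed Grignard opening of the epoxide at its CH2 terminus (SN2) leaves the oxygen-bearing quaternary centre of 1 untouched, so its configuration is carried over (R becomes S only through a change of CIP priorities).

**Step 2**
Reactants: 3 (2S)-2,4-dimethylpent-4-ene-1,2-diol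
Product: 5 (2S)-2-methyl-2-(2-methylprop-2-en-1-yl)oxirane, via primary monotosylate 4 (not isolated)
Conditions: NaH (2.2 equiv), THF, 0 °C; then N-tosylimidazole (1.05 equiv), 0 °C → rt
Reagents that add atoms: none
Why: Selective sulfonylation of the primary alkoxide followed by intramolecular Williamson closure by the tertiary alkoxide re-forms an epoxide on the other arm without breaking any bond to the stereocentre.

**Step 3**
Reactants: 5 (2S)-2-methyl-2-(2-methylprop-2-en-1-yl)oxirane
Product: 6 (2S)-2-methyl-2-(2-methylprop-2-en-1-yl)oxetane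
Conditions: Me3S(O)I (3 equiv), KOt-Bu (3 equiv), t-BuOH, 50 °C, 72 h
Reagents that add atoms: trimethylsulfoxonium iodide, C[S+](C)(C)=O.[I-]
Why: Corey–Chaykovsky ring expansion, in which the sulfoxonium ylide opens the epoxide at CH2 and the tertiary alkoxide then displaces DMSO (4-exo-tet), so the quaternary centre is retained.

**Step 4**
Reactants: 6 (2S)-2-methyl-2-(2-methylprop-2-en-1-yl)oxetane
Product: 8 1-[(2R)-2-methyloxetan-2-yl]propan-2-one, via secondary ozonide 7 (not isolated)
Conditions: O3, CH2Cl2, −78 °C; then Me2S, −78 °C → rt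
Reagents that add atoms: ozone, [O-][O+]=O
Why: Ozonolysis of the 1,1-disubstituted alkene with reductive work-up unmasks the methyl ketone while the oxetane and its stereocentre are not involved (R now only by priority change).

**Step 5**
Reactants: 8 1-[(2R)-2-methyloxetan-2-yl]propan-2-one
Product: 10 3-[(2R)-2-methyloxetan-2-yl]prop-1-en-2-yl trifluoromethanesulfonate, via potassium enolate 9 (not isolated)
Conditions: KN(SiMe3)2 (1.1 equiv), THF, −78 °C; then PhNTf2 (1.15 equiv), −78 → 0 °C
Reagents that add atoms: N-phenylbis(trifluoromethanesulfonimide), O=S(=O)(N(c1ccccc1)S(=O)(=O)C(F)(F)F)C(F)(F)F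
Why: Kinetic deprotonation at the unhindered methyl group (the other α-CH2 is neopentyl-like) and O-sulfonylation of the enolate give the terminal enol triflate needed for cross-coupling.

**Step 6**
Reactants: 11 (2S)-3-bromo-2-methylpropan-1-ol
Product: 12 {[(2S)-3-bromo-2-methylpropyl]oxy}(tert-butyl)dimethylsilane
Conditions: TBSCl, imidazole, CH2Cl2, 0 °C → rt
Reagents that add atoms: tert-butyldimethylsilyl chloride, CC(C)(C)[Si](C)(C)Cl
Why: Silyl ether protection keeps the hydroxyl from quenching the Grignard reagent in step 8 and does not touch the stereocentre.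

**Step 7**
Reactants: 13 phenylmagnesium bromide; 14 1,5-dibromopentane
Product: 15 (5-bromopentyl)benzene
Conditions: 14 (3 equiv), Li2CuCl4 (3 mol %), NMP (4 equiv), THF, 0 °C → rt
Reagents that add atoms: none
Why: Copper-catalysed Kochi cross-coupling of the Grignard reagent with a primary alkyl bromide, held at mono-substitution by the excess of dibromide.

**Step 8**
Reactants: 15 (5-bromopentyl)benzene; 12 {[(2S)-3-bromo-2-methylpropyl]oxy}(tert-butyl)dimethylsilane
Product: 17 tert-butyl(dimethyl){[(2R)-2-methyl-8-phenyloctyl]oxy}silane, via 5-phenylpentylmagnesium bromide 16 (not isolated)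
Conditions: Mg, THF, 40 °C; then 12, Li2CuCl4 (3 mol %), NMP (4 equiv), THF, −10 °C → rt
Reagents that add atoms: none
Why: Copper-catalysed Kochi sp3–sp3 coupling at the primary bromide leaves the adjacent methyl-bearing centre from 11 intact (S becomes R by priority change), and this is the side-chain stereocentre C7 of the target.

**Step 9**
Reactants: 17 tert-butyl(dimethyl){[(2R)-2-methyl-8-phenyloctyl]oxy}silane
Product: 18 (2R)-2-methyl-8-phenyloctan-1-ol
Conditions: p-TsOH·H2O (5 mol %), MeOH, rt
Reagents that add atoms: none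
Why: Acid-catalysed methanolysis removes the primary silyl ether without affecting anything else.

**Step 10**
Reactants: 18 (2R)-2-methyl-8-phenyloctan-1-ol
Product: 19 [(7R)-8-iodo-7-methyloctyl]benzene
Conditions: I2, PPh3, imidazole, CH2Cl2, 0 °C → rt
Reagents that add atoms: iodine, II
Why: Appel-type iodination (SN2 at the primary carbon) gives the iodide for zinc insertion without touching the neighbouring stereocentre.

**Step 11**
Reactants: 19 [(7R)-8-iodo-7-methyloctyl]benzene; 10 3-[(2R)-2-methyloxetan-2-yl]prop-1-en-2-yl trifluoromethanesulfonate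
Product: 21 (2S)-2-methyl-2-[(4R)-4-methyl-2-methylidene-10-phenyldecyl]oxetane, via alkylzinc iodide 20 (not isolated)
Conditions: Zn dust, LiCl, THF, 40 °C; then 10, Pd(dppf)Cl2 (4 mol %), THF, 50 °C
Reagents that add atoms: none
Why: Negishi sp3–sp2 cross-coupling joins the C1–C5 and C6–C13 halves at C5–C6 without touching either stereocentre.

**Step 12**
Reactants: 21 (2S)-2-methyl-2-[(4R)-4-methyl-2-methylidene-10-phenyldecyl]oxetane
Product: 22 triethyl({(4R)-2,4-dimethyl-1-[(2R)-2-methyloxetan-2-yl]-10-phenyldecan-2-yl}peroxy)silane (about 1:1 mixture of the two C2 epimers)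
Conditions: Co(acac)2 (10 mol %), O2 (1 atm), Et3SiH (2 equiv), ClCH2CH2Cl, rt
Reagents that add atoms: dioxygen, O=O; triethylsilane, CC[SiH](CC)CC
Why: Mukaiyama–Isayama hydroperoxysilylation, in which H-atom transfer to the CH2 terminus gives a tertiary radical that is trapped by O2 and silylated; the new peroxide-bearing centre (C5 of the target) forms without facial control and the oxetane is untouched.

**Step 13**
Reactants: 22 triethyl({(4R)-2,4-dimethyl-1-[(2R)-2-methyloxetan-2-yl]-10-phenyldecan-2-yl}peroxy)silane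
Product: 24 2-[(3S,5S)-3,5-dimethyl-5-[(2R)-2-methyl-8-phenyloctyl]-1,2-dioxolan-3-yl]ethan-1-ol, via tertiary hydroperoxide 23 (not isolated)
Conditions: p-TsOH·H2O (0.2 equiv), MeOH (10 equiv), CH2Cl2, 0 °C → rt; silica gel chromatography
Reagents that add atoms: none
Why: Acid methanolysis frees the hydroperoxide, which opens the protonated oxetane at its tertiary carbon in a 5-exo ring closure with inversion and so fixes C3; the two dioxolanes epimeric at C5 are diastereomers, and the (3S,5S) isomer from the (2S,4R) epimer of 22 is isolated by chromatography.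

**Step 14**
Reactants: 24 2-[(3S,5S)-3,5-dimethyl-5-[(2R)-2-methyl-8-phenyloctyl]-1,2-dioxolan-3-yl]ethan-1-ol
Product: 25 methyl 2-[(3R,5S)-3,5-dimethyl-5-[(2R)-2-methyl-8-phenyloctyl]-1,2-dioxolan-3-yl]acetate
Conditions: pyridinium dichromate (6 equiv), MeOH (6 equiv), DMF, rt
Reagents that add atoms: methanol, CO
Why: Chromium oxidation in the presence of methanol (alcohol to aldehyde to methyl hemiacetal to ester) gives the methyl ester in one operation; both ring carbons are fully substituted, so nothing can epimerise (3S becomes 3R only by priority change).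

## Compound list

1 | [(2R)-2-methyloxiran-2-yl]methanol | C[C@@]1(CO)CO1 | starting material
2 | prop-1-en-2-ylmagnesium bromide | CC(=C)[Mg]Br | starting material
3 | (2S)-2,4-dimethylpent-4-ene-1,2-diol | C[C@@](O)(CO)CC(C)=C | intermediate
4 | (2S)-2-hydroxy-2,4-dimethylpent-4-en-1-yl 4-methylbenzenesulfonate | C[C@@](O)(COS(=O)(=O)c1ccc(C)cc1)CC(C)=C | intermediate
5 | (2S)-2-methyl-2-(2-methylprop-2-en-1-yl)oxirane | C[C@@]1(CO1)CC(C)=C | intermediate
6 | (2S)-2-methyl-2-(2-methylprop-2-en-1-yl)oxetane | C[C@@]1(CCO1)CC(C)=C | intermediate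
7 | 3-methyl-3-{[(2R)-2-methyloxetan-2-yl]methyl}-1,2,4-trioxolane (both epimers at the trioxolane carbon) | C[C@@]1(CCO1)CC2(C)OCOO2 | intermediate
8 | 1-[(2R)-2-methyloxetan-2-yl]propan-2-one | C[C@@]1(CCO1)CC(C)=O | intermediate
9 | potassium 3-[(2R)-2-methyloxetan-2-yl]prop-1-en-2-olate | C[C@@]1(CCO1)CC(=C)[O-].[K+] | intermediate
10 | 3-[(2R)-2-methyloxetan-2-yl]prop-1-en-2-yl trifluoromethanesulfonate | C[C@@]1(CCO1)CC(=C)OS(=O)(=O)C(F)(F)F | intermediate
11 | (2S)-3-bromo-2-methylpropan-1-ol | OC[C@H](C)CBr | starting material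
12 | {[(2S)-3-bromo-2-methylpropyl]oxy}(tert-butyl)dimethylsilane | CC(C)(C)[Si](C)(C)OC[C@H](C)CBr | intermediate
13 | phenylmagnesium bromide | Br[Mg]c1ccccc1 | starting material
14 | 1,5-dibromopentane | BrCCCCCBr | starting material
15 | (5-bromopentyl)benzene | BrCCCCCc1ccccc1 | intermediate
16 | (5-phenylpentyl)magnesium bromide | Br[Mg]CCCCCc1ccccc1 | intermediate
17 | tert-butyl(dimethyl){[(2R)-2-methyl-8-phenyloctyl]oxy}silane | CC(C)(C)[Si](C)(C)OC[C@H](C)CCCCCCc1ccccc1 | intermediate
18 | (2R)-2-methyl-8-phenyloctan-1-ol | OC[C@H](C)CCCCCCc1ccccc1 | intermediate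
19 | [(7R)-8-iodo-7-methyloctyl]benzene | IC[C@H](C)CCCCCCc1ccccc1 | intermediate
20 | iodo[(2R)-2-methyl-8-phenyloctyl]zinc | I[Zn]C[C@H](C)CCCCCCc1ccccc1 | intermediate
21 | (2S)-2-methyl-2-[(4R)-4-methyl-2-methylidene-10-phenyldecyl]oxetane | C[C@@]1(CCO1)CC(=C)C[C@H](C)CCCCCCc2ccccc2 | intermediate
22 | triethyl({(4R)-2,4-dimethyl-1-[(2R)-2-methyloxetan-2-yl]-10-phenyldecan-2-yl}peroxy)silane (both C2 epimers) | C[C@@]1(CCO1)CC(C)(OO[Si](CC)(CC)CC)C[C@H](C)CCCCCCc2ccccc2 | intermediate
23 | (4R)-2,4-dimethyl-1-[(2R)-2-methyloxetan-2-yl]-10-phenyldecan-2-yl hydroperoxide (both C2 epimers) | C[C@@]1(CCO1)CC(C)(OO)C[C@H](C)CCCCCCc2ccccc2 | intermediate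
24 | 2-[(3S,5S)-3,5-dimethyl-5-[(2R)-2-methyl-8-phenyloctyl]-1,2-dioxolan-3-yl]ethan-1-ol | OCC[C@@]1(C)C[C@](C)(C[C@H](C)CCCCCCc2ccccc2)OO1 | intermediate
25 | methyl 2-[(3R,5S)-3,5-dimethyl-5-[(2R)-2-methyl-8-phenyloctyl]-1,2-dioxolan-3-yl]acetate | COC(=O)C[C@@]1(C)C[C@](C)(C[C@H](C)CCCCCCc2ccccc2)OO1 | target

## Step count and risks

Total step count: 14.
Longest linear sequence: 9 (steps 1–5 and 11–14); the branch through steps 6–10 is 8 to the target.

Steps most likely to fail:

**Step 12 (with its consequence in step 13).** The radical trapping gives no control at C5, so at best half of the material is the wanted epimer, and reduction to the tertiary alcohol can compete. The fallback sets out from 21 and replaces the radical chemistry by an ionic sequence. Ethereal H2O2 with catalytic TMSOTf at −78 °C opens the oxetane at its tertiary carbon with inversion to give (3R,7R)-3-hydroperoxy-3,7-dimethyl-5-methylidene-13-phenyltridecan-1-ol F5. Hg(OAc)2 then closes the ring by 5-exo cycloperoxymercuration to the organomercurial (acetato){[(3S)-3-(2-hydroxyethyl)-3-methyl-5-[(2R)-2-methyl-8-phenyloctyl]-1,2-dioxolan-5-yl]methyl}mercury F6, and alkaline NaBH4 removes the metal. This comes back to the route at 24, again with its C5 epimer, which is separated as in step 13; the fallback does not cure the lack of control at C5 either.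

**Step 5 (and with it the coupling in step 11).** Base may enolise ketone 8 toward the ring-side CH2, which can open the oxetane by β-elimination or give the wrong triflate. The fallback sets out from 19 and 8 and uses no strong base. Mg insertion into 19 gives [(2R)-2-methyl-8-phenyloctyl]magnesium iodide F1, which adds to 8 in the presence of anhydrous CeCl3 (THF, −78 °C) to give the tertiary alcohol (4R)-2,4-dimethyl-1-[(2R)-2-methyloxetan-2-yl]-10-phenyldecan-2-ol F2. Burgess dehydration (THF, 50 °C) gives 21 together with its double-bond isomers (2S)-2-[(4R)-2,4-dimethyl-10-phenyldec-2-en-1-yl]-2-methyloxetane F3 and (2R)-2-[(4R)-2,4-dimethyl-10-phenyldec-1-en-1-yl]-2-methyloxetane F4. The unseparated alkenes go through the conditions of step 12, where all three give the same tertiary radical, so the route is rejoined at 22.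

**Step 14.** The oxidation passes through a β-peroxy aldehyde that can eliminate, and the one-pot ester formation may stall at the aldehyde or acid. The fallback sets out from 24: TEMPO (cat.) with PhI(OAc)2 in MeCN–water gives 2-[(3R,5S)-3,5-dimethyl-5-[(2R)-2-methyl-8-phenyloctyl]-1,2-dioxolan-3-yl]acetic acid F7, which is methylated with trimethylsilyldiazomethane in MeOH–toluene. It comes back to the route at 25.

## Further compounds

F1 | step 5 | [(2R)-2-methyl-8-phenyloctyl]magnesium iodide | I[Mg]C[C@H](C)CCCCCCc1ccccc1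
F2 | step 5 | (4R)-2,4-dimethyl-1-[(2R)-2-methyloxetan-2-yl]-10-phenyldecan-2-ol (both C2 epimers) | C[C@@]1(CCO1)CC(C)(O)C[C@H](C)CCCCCCc2ccccc2
F3 | step 5 | (2S)-2-[(4R)-2,4-dimethyl-10-phenyldec-2-en-1-yl]-2-methyloxetane (E and Z) | C[C@@]1(CCO1)CC(C)=C[C@H](C)CCCCCCc2ccccc2
F4 | step 5 | (2R)-2-[(4R)-2,4-dimethyl-10-phenyldec-1-en-1-yl]-2-methyloxetane (E and Z) | C[C@@]1(CCO1)C=C(C)C[C@H](C)CCCCCCc2ccccc2
F5 | step 12 | (3R,7R)-3-hydroperoxy-3,7-dimethyl-5-methylidene-13-phenyltridecan-1-ol | OCC[C@@](OO)(C)CC(=C)C[C@H](C)CCCCCCc1ccccc1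
F6 | step 12 | (acetato){[(3S)-3-(2-hydroxyethyl)-3-methyl-5-[(2R)-2-methyl-8-phenyloctyl]-1,2-dioxolan-5-yl]methyl}mercury (both C5 epimers) | OCC[C@@]1(C)CC(C[Hg]OC(C)=O)(C[C@H](C)CCCCCCc2ccccc2)OO1
F7 | step 14 | 2-[(3R,5S)-3,5-dimethyl-5-[(2R)-2-methyl-8-phenyloctyl]-1,2-dioxolan-3-yl]acetic acid | OC(=O)C[C@@]1(C)C[C@](C)(C[C@H](C)CCCCCCc2ccccc2)OO1
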